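(The data stem from a simulated flask with made-up constants, noise included.)

Of the E charged to the north-west run, 35% is left at 120 min, so 65.0% has been spent, and X stands at 39%. In each flask E is dosed into stirred G at one temperature. The X formed per E spent here is 0.600; I call this the yield on spent E, the selectivity. At 40.0 min the same run reads 0.576, so in the north-west run the ratio is nearly constant and I freeze it. It does not hold for every recipe: the west run, with about half that G and with 0.059 M of E against 0.040 M, reads 0.364 at 120 min, and there two settings differ at once. Grey, blue and teal each carry 0.0649 M of G, like the north-west run, but 0.059 M of E, like the west run, so for them I use the frozen ratio as a rough value.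

| flask | E | G | temperature | remark | time |
|---|---|---|---|---|---|
| north-west | 0.040 M (fed, over 5.0 min) | 0.0649 M | 18 °C | run made earlier; the fed solution adds 0.25 times the starting volume |  |
| south | 0.088 M (fed, over 5.0 min) | 0.0649 M | 34 °C | run made earlier; the fed solution adds 0.25 times the starting volume |  |
| west | 0.059 M (fed, over 5.0 min) | 0.032 M | 18 °C | run made earlier; the fed solution adds 0.25 times the starting volume |  |
| grey | 0.059 M (fed, over 5.0 min) | 0.0649 M | 10 °C | the fed solution adds 0.25 times the starting volume | 2.0 h |
| blue | 0.059 M (fed, over 5.0 min) | 0.0649 M | 40 °C | the fed solution adds 0.25 times the starting volume | 2.0 h |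
| teal | 0.059 M (fed, over 5.0 min) | 0.0649 M | 25 °C | the fed solution adds 0.25 times the starting volume | 2.0 h |

- north-west (time / min: X / %, E / %): 20.0: 11, 82; 40.0: 19, 67; 60.0: 25, 55; 80.0: 32, 46; 90.0: 35, 44; 120: 39, 35
- south (time / min: X / %, E / %): 2.50: 0, 46; 8.00: 12, 71; 12.0: 19, 56; 20.0: 22, 39; 30.0: 23, 28; 40.0: 21, 19
- west (time / min: X / %, E / %): 25.0: 7, 84; 50.0: 14, 69; 80.0: 17, 58; 90.0: 18, 53; 120: 20, 45

(each reading ± 1.5 percentage points)

* the best flask by amount of X, in percent of the E charged; "all alike" if 1.5 percentage points covers them all (grey / blue / teal / all alike)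
* amount of X at the end, in percent of the E charged, grey
* amount of X at the end, in percent of the E charged, blue
* amount of X at the end, in percent of the E charged, teal

- charges are per starting volume, the dose included; the dosed solution carries all of it
- percentages count the whole charge, also what has not yet gone in

One extreme is a cold flask that keeps its X, where X is 0.600 times the E spent. The other is the south run, read at 40.0 min, whose yield has sunk to 0.259, lower than the frozen one. Grey I put at the first extreme, and for it I need the E spent. Taking the fall of E as first order, roughly, since the charges differ, the north-west run gives 0.00812 min⁻¹ and the south run 0.0386 min⁻¹. Grey lies half as far below the north-west temperature as the south run lies above it, so I divide by the square root of their ratio and get 0.00372 min⁻¹. Over 2.0 h that spends 36.0%, which makes X in grey 21.6%. For teal, at 25 °C, the same scaling between the two runs gives 0.0161 min⁻¹, and over 2.0 h that spends 85.4%. With a yield midway between the extremes, which is a guess, X in teal comes to 36.7%, more than grey. Blue is hotter than the south run, so I expect less than 25.9%. My choice is teal.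

The forecast gives 24% for grey, 0.5% for blue and 27% for teal: “Teal is probably best, narrowly over grey.” Its grey stands above mine, and its teal stands below mine.

    2 E → Q (k = 0.00231 M⁻¹ s⁻¹, Ea = 76.0 kJ mol⁻¹)
    E + G → X + Z (k = 0.00462 M⁻¹ s⁻¹, Ea = 66.0 kJ mol⁻¹)
    X ⇌ J (K = 23.0, k = 1.15 × 10⁻⁴ s⁻¹, Ea = 99.0 kJ mol⁻¹, ΔH = −3.00 kJ mol⁻¹)
    E + Z → D (k = 4.02 × 10⁻⁴ M⁻¹ s⁻¹, Ea = 72.0 kJ mol⁻¹)
    (constants at 25 °C)

The flasks give 25.4% in grey, 4.03% in blue and 30.0% in teal, so teal is best. In teal at 2.00 h, J stands at 20.9% beside X. The yield on spent E in teal is 0.359, which lies between 0.259 and 0.600. In grey, 44.2% of the E is spent, and the yield there is 0.574.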